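**Plan**
1. Achiral germacrone 1 supplies all fifteen skeletal carbons, the C8 ketone and both ring methyls; 3-methylbut-2-enoic acid 2 supplies the ester.
2. Retrosynthetic cuts, in order: the O3–acyl bond; the C11–O bond (with C6=C7 moved back to C7=C11); the C3–O and C4–O bonds of the cis-diol; last the C5–C10 ring-fusion bond.
3. Enabling feature (eudesmane numbering; ring A = C1, C2, C3, C4, C5, C10; ring B = C5, C6, C7, C8, C9, C10): the bond shared by ring A and ring B, C5–C10, spans a ten-membered carbocycle. Opening it gives (E,E)-germacra-1(10),4,7(11)-trien-8-one, whose C1=C10 and C4=C5 alkenes face each other and already carry the C4 and C10 methyls.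
4. Forward: one proton-triggered transannular C5–C10 closure forms ring A and ring B together; then C3/C4 dihydroxylation, C11 oxygenation with alkene shift into ring B, and O3 acylation.
5. Stereochemistry: C5 and C10 absolute from a chiral acid, relative (trans) from the E,E geometry; C3 and C4 from α-face osmylation anti to the axial C10 methyl; C11 is not stereogenic.

Key step: step 1

Remark on the chemistry: α means the face opposite the C10 methyl. Which antipode of the chiral acid leads to the (5R,10R) series has to be found by experiment.

**Step 1**
Reactants: 1 germacrone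
Product: 3 (5R,10R)-eudesma-3,7(11)-dien-8-one
Conditions: IDPi [imidodiphosphorimidic acid from two homochiral 3,3'-bis(3,5-bis(trifluoromethyl)phenyl)-BINOL units, core P(=NSO2CF3)–NH–P(=NSO2CF3)] (5 mol%) as the single enantiomer that leads to 3, (CF3)3COH/CHCl3, −20 °C
Reagents that add atoms: none
Why: Proposed new method: the confined acid, hydrogen-bonded to the C8 carbonyl, should protonate C1 of the C1=C10 alkene in one of the two interconverting planar-chiral crossed conformers of 1; the tertiary C10 cation is then captured across the ring by C5 of the C4=C5 alkene, and the resulting tertiary C4 cation is discharged when the counter-anion removes H3, which returns the catalyst. The closest known reaction types are the acid-promoted transannular cyclisation of germacrone and other (E,E)-germacra-1(10),4-dienes to racemic trans-eudesmanes, and the imidodiphosphorimidate-catalysed, proton-initiated enantioselective cyclisation of acyclic polyenes. The single C5–C10 bond closes both rings at once, ring A in the 6-endo mode and ring B in the 6-exo mode of attack of the C4=C5 alkene on C10, both transannular within the ten-membered ring. C5 and C10 should take their relative configuration (5α-H, 10β-methyl, trans fusion) from anti addition across the two E alkenes held parallel and crossed, and their absolute configuration from the catalyst pocket, which can select one conformer enantiomer in a dynamic kinetic sense because 1 has no stereocentre. The step needs protonation at C1 rather than C5 and loss of H3 rather than H5 or H15: the first is favoured because only the C10 cation can close a six-membered ring through a tertiary cation and the carbonyl anchors the acid next to C9/C10/C1, while the second has to be secured by the anion reaching the exposed axial 3α-H more easily than the ring-fusion 5-H.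

**Step 2**
Reactants: 3 (5R,10R)-eudesma-3,7(11)-dien-8-one
Product: 4 3α,4α-dihydroxy-5αH-eudesm-7(11)-en-8-one
Conditions: K2OsO4·2H2O (2 mol%), NMO (N-methylmorpholine N-oxide), acetone/H2O, 0 °C to rt; then aq. Na2SO3
Reagents that add atoms: N-methylmorpholine N-oxide, C[N+]1([O-])CCOCC1; water, O (both oxygens are passed on through OsO4, O=[Os](=O)(=O)=O)
Why: Catalytic osmium tetroxide syn-dihydroxylation with NMO as reoxidant: the electron-rich trisubstituted C3=C4 alkene should react far faster than the tetrasubstituted, carbonyl-conjugated C7=C11 alkene, and the addition should occur on the α face, away from the axial 10β-methyl that shields the β face of C4, which sets 3α-OH (3R) and 4α-OH/4β-CH3 (4S) together.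

**Step 3**
Reactants: 4 3α,4α-dihydroxy-5αH-eudesm-7(11)-en-8-one
Product: 6 3α,4α,11-trihydroxy-5αH-eudesm-6-en-8-one, via 11-hydroperoxide 5 (not isolated)
Conditions: O2, hν (visible), TPP (5,10,15,20-tetraphenylporphyrin, cat.), CH2Cl2, 0 °C; then PPh3, 0 °C to rt
Reagents that add atoms: dioxygen, O=O
Why: Schenck ene reaction of singlet oxygen with the s-cis α-alkylidene ketone, followed by phosphine reduction: as is usual for α,β-unsaturated carbonyl compounds, oxygen should bond to the β-carbon C11 and the hydrogen should come from the group geminal to the carbonyl on the α-carbon (an axial C6–H), so the alkene moves to C6=C7 and stays conjugated with C8=O; PPh3 then cleaves the O–O bond of 5 to the tertiary alcohol, and no stereocentre is made or touched because C11 carries two methyls.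

**Step 4**
Reactants: 6 3α,4α,11-trihydroxy-5αH-eudesm-6-en-8-one; 2 3-methylbut-2-enoic acid
Product: 7 4α,11-dihydroxy-8-oxo-5αH-eudesm-6-en-3α-yl 3-methylbut-2-enoate (target)
Conditions: DCC (N,N'-dicyclohexylcarbodiimide), DMAP (4-dimethylaminopyridine, cat.), CH2Cl2, 0 °C to rt
Reagents that add atoms: none
Why: Steglich esterification: the acylpyridinium formed from 2, DCC and DMAP should acylate only the secondary O3 hydroxyl, the tertiary C4 and C11 hydroxyls being too hindered at room temperature, and C3 keeps its configuration because the C3–O bond is not broken.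

**Compound list**
1 | germacrone, (3E,7E)-3,7-dimethyl-10-(propan-2-ylidene)cyclodeca-3,7-dien-1-one | O=C1C/C(C)=C/CC/C(C)=C/CC1=C(C)C | starting material
2 | 3-methylbut-2-enoic acid | CC(C)=CC(=O)O | starting material
3 | (5R,10R)-eudesma-3,7(11)-dien-8-one (5α-H, 10β-methyl, trans-fused) | CC1=CCC[C@]2(C)CC(=O)C(=C(C)C)C[C@@H]12 | intermediate
4 | (3R,4S,5R,10R)-3α,4α-dihydroxy-5αH-eudesm-7(11)-en-8-one | O[C@@H]1CC[C@]2(C)CC(=O)C(=C(C)C)C[C@H]2[C@]1(C)O | intermediate
5 | (3R,4S,5R,10R)-11-hydroperoxy-3α,4α-dihydroxy-5αH-eudesm-6-en-8-one (formed in the flask, not isolated) | O[C@@H]1CC[C@]2(C)CC(=O)C(C(C)(C)OO)=C[C@H]2[C@]1(C)O | intermediate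
6 | (3R,4S,5R,10R)-3α,4α,11-trihydroxy-5αH-eudesm-6-en-8-one | O[C@@H]1CC[C@]2(C)CC(=O)C(C(C)(C)O)=C[C@H]2[C@]1(C)O | intermediate
7 | (3R,4S,5R,10R)-4,11-dihydroxy-8-oxoeudesm-6-en-3-yl 3-methylbut-2-enoate (CNP0175033.1) | CC(C)=CC(=O)O[C@@H]1CC[C@]2(C)CC(=O)C(C(C)(C)O)=C[C@H]2[C@]1(C)O | target

**Step count and risks**
Total steps: 4. Longest linear sequence: 4 steps (1 → 3 → 4 → 6 → 7).

Steps most likely to fail:

1. Step 1 (proposed new method). The catalyst may not discriminate well enough between the two enantiomeric ring conformers, and the C4 cation may lose a proton toward C5 or C15 instead of C3. Fallback, setting out from 1: the long-known cyclisation with a strong achiral Brønsted acid (for example p-TsOH·H2O in CH2Cl2) should give the trans-fused dienone as a racemate, that is 3 together with its mirror image (5S,10S)-eudesma-3,7(11)-dien-8-one F1. After removal of the Δ4 and Δ4(15) isomers on AgNO3-impregnated silica, the enantiomers would be separated by preparative chromatography on a polysaccharide-carbamate chiral stationary phase. The (5R,10R) antipode is 3, where the route is rejoined.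

2. Step 3. The ene reaction of the electron-poor alkene may be slow, and regiocontrol may be lost through hydrogen abstraction from the C12/C13 methyls, which puts the oxygen on C7. Fallback, setting out from 4 and returning at 7:
   - Weitz–Scheffer epoxidation (30% H2O2, NaOH, MeOH, 0 °C) should give 7,11-epoxy-3α,4α-dihydroxy-5αH-eudesman-8-one F2 (either C7 epimer serves).
   - Reductive cleavage of the α C7–O bond with SmI2 (THF/MeOH, −90 °C) should give the β-hydroxy ketone 3α,4α,11-trihydroxy-5αH-eudesman-8-one F3.
   - Steglich esterification of O3 with 2 (DCC, DMAP, CH2Cl2) should give 4α,11-dihydroxy-8-oxo-5αH-eudesman-3α-yl 3-methylbut-2-enoate F4.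
   - α,β-Dehydrogenation with IBX (2-iodoxybenzoic acid, DMSO, 65–75 °C) can only run toward C6, since C10 and C11 carry no hydrogen, and should give 7 directly.

3. Step 4. Acylation of the axial, neopentyl-like 3α-hydroxyl may be slow, which would let the activated acid rearrange to the N-acylurea or isomerise under base to the deconjugated 3-methylbut-3-enoyl unit. Fallback, setting out from 6 and returning at 7: heating 6 with Bu2SnO (toluene, reflux, azeotropic removal of water) should give the cyclic tin alkoxide 3,4-O-dibutylstannylene acetal of 6 F5. This is then acylated at the secondary oxygen with commercial 3-methylbut-2-enoyl chloride (CH2Cl2, 0 °C, no amine base), and aqueous work-up should give 7.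

**Further compounds**
F1 | step 1 | (5S,10S)-eudesma-3,7(11)-dien-8-one (mirror image of 3) | CC1=CCC[C@@]2(C)CC(=O)C(=C(C)C)C[C@H]12
F2 | step 3 | 7,11-epoxy-3α,4α-dihydroxy-5αH-eudesman-8-one (C7 not defined) | O[C@@H]1CC[C@]2(C)CC(=O)C3(OC3(C)C)C[C@H]2[C@]1(C)O
F3 | step 3 | 3α,4α,11-trihydroxy-5αH-eudesman-8-one (C7 not defined) | O[C@@H]1CC[C@]2(C)CC(=O)C(C(C)(C)O)C[C@H]2[C@]1(C)O
F4 | step 3 | 4α,11-dihydroxy-8-oxo-5αH-eudesman-3α-yl 3-methylbut-2-enoate (C7 not defined) | CC(C)=CC(=O)O[C@@H]1CC[C@]2(C)CC(=O)C(C(C)(C)O)C[C@H]2[C@]1(C)O
F5 | step 4 | 3,4-O-dibutylstannylene acetal of 6 | CCCC[Sn]1(CCCC)O[C@@H]2CC[C@]3(C)CC(=O)C(C(C)(C)O)=C[C@H]3[C@]2(C)O1
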